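## Structural features

Lasiodiplactone A (20) is a 12/6/6/5 tetracycle built on one pentasubstituted benzene ring. In furo[2,3-b]chromene numbering (O1, C2, C3, C3a, C4, C4a, C5–C8, C8a, O9, C9a) the arene carries the lactone carbonyl on C6 and the heptamethylene chain on C5, so the twelve-membered lactone is fused at C5–C6; C7 bears OCH3, C8 is the only aromatic CH, and C8a and C4a carry the aryl oxygen O9 and the benzylic CH2 (C4) of a cis-fused tetrahydrofuro-pyran. Three contiguous stereocentres sit in the furan ring: C3 (CH3), C3a (ring-fusion H) and the ketal carbon C9a (CH3), all S, with the C3 methyl trans to C4 and cis to the C9a methyl. The fourth stereocentre, the (R)-configured O–CH(CH3) of the lactone, is remote from them. Fragile points are the mixed aryl/alkyl ketal (acid), C3a whenever the ketal is open as a methyl ketone (epimerisation), and the benzoate C–O bond towards strong one-electron reductants. The real difficulty is the ester: its carbonyl lies between two ortho substituents, so intermolecular acyl substitution is slow, and closing a twelve-membered ring through it adds an entropic penalty; a lesser problem is placing the C4 carbon on the arene between an oxygen and an alkyl group. The plan exploits the six-atom run C(=O)–O–CH(CH3)–CH2–CH2–CH2 of the macrocycle: with a sulfonyl group on the fourth ring carbon from the lactone oxygen, these atoms map onto an aryl ketone in an eight-membered carbocycle (C6, C=O, Cα, four CH2, C5) whose α-carbon holds PhSO2 and an (R)-3-hydroxybutyl arm, and attack of the arm's alkoxide on the ketone followed by cleavage of the C(=O)–Cα bond delivers the hindered ester and the large ring together.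

## Logic of the disconnections

20 from 19. The C–H bond on the fourth ring carbon from the lactone oxygen is traced back to a C–SO2Ph bond. The sulfone is only an activating group for the preceding step, so nothing of the skeleton changes. The demand is a reductant that cleaves an unactivated secondary alkyl phenyl sulfone but spares the benzoate C–O bond and the ketal.

19 from 17 (through 18). The acyl C–O bond of the lactone is cut and the acyl carbon is reconnected to the sulfonyl-bearing carbon. The twelve-membered ring becomes an eight-membered aryl ketone with a four-atom hydroxyalkyl arm on its α-carbon. The reason is that the ester bond is then made intramolecularly through a six-membered ring, with no macrocyclisation and no bimolecular attack on a hindered carbonyl. The demand is an alkoxide base with a proton source for the released carbanion, and a substrate with no other base-labile site; the quaternary centre may be either epimer.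

17 from 14 and 16; 16 from 15. The bond from the quaternary carbon to the first CH2 of the arm is cut. This traces the carbinol stereocentre to a purchased enantiopure diol instead of an asymmetric reduction of a methyl alkyl ketone, for which small-molecule catalysts are poorly selective. The demand is C- rather than O-alkylation of a hindered, stabilised enolate, under a base too weak to start the ring expansion. 16 needs only a primary-selective hydroxyl-to-iodide exchange in 15.

14 from 13. The bond between the ketone carbon and the sulfonyl carbon is cut, an intramolecular acylation of a sulfonyl carbanion by the benzoate. The gain is an open-chain ω-sulfonyl ester. The demand is the hardest before the key step: eight-membered ring closure on a shielded ester, which needs high dilution and relies on irreversible enolate formation of the product.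

13 from 11 and 12; 11 from 9 and 10. The C–S bond and then the bond between the benzylic carbon on C5 and the next CH2 are cut. The chain is introduced in two operations because a halide already carrying the sulfone would be deprotonated next to sulfur by the benzylic anion and would close to a cyclobutyl sulfone; a dihalide without acidic hydrogens avoids this at no cost in steps. The demand is clean lateral metalation of the C5 methyl of 9, the only benzylic position conjugated with the ester.

9 from 7 (through 8). The C9a–CH3 bond and the C9a–O9 bond are cut, giving a γ-lactone and a free phenol. The gain is that the ketal, its methyl group and the C9a configuration all arise in one operation, the cis ring fusion being dictated by C3a. The demand is a methyl nucleophile that adds once to the lactone and leaves the hindered benzoate alone.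

7 from 6; 6 from 4 and 5. After removal of the phenol protecting group the C4–C3a bond is cut, an enolate alkylation. C3 is purchased in 5 and C3a is set trans to it by approach anti to the methyl group. The demand is a benzylic halide on the fully substituted arene.

4 from 3; 3 from 1 (through 2). The aryl–CH2Cl bond is cut, an electrophilic substitution at the position ortho to one alkoxy group and para to the other, and the two phenols of 1 are told apart by their different acidity. The demand is that the second ortho position, between the two oxygens, stays untouched and that the benzyl ether survives the acid.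

## Other disconnections considered

Alternative 1: The cut is the arene bond between the ester-bearing and the chain-bearing carbon, with both phenolic carbons returned to ketones. It leads to the sixteen-membered triketo lactone A1, in which the carbon between the second and third ketone carries the (3S,4S)-lactonylmethyl group. In the forward step base would let the CH2 of the β-keto ester attack, across the ring, the ketone next to the heptamethylene chain; loss of water and enolisation would give the resorcylate A2 with the twelve-membered lactone already in place.
- In favour: arene and lactone appear together, the arene substitution pattern is fixed by the chain, and no auxiliary group has to be removed afterwards.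
- Against: A1 is a base-sensitive 1,3,5-tricarbonyl macrocycle that itself needs a sixteen-membered ring closure. Pyranone formation and other aldol modes compete with the wanted one. The lactonylmethyl branch cannot be introduced regioselectively by alkylating a triketone, so it must be built into one of the acyl fragments. After A2, methyl addition, ketalisation and methylation of the chelated phenol still follow.
- Comparison: this plan is the equal of the chosen one in avoiding a bimolecular attack on the hindered benzoate, and better in that no regiochemical question of aromatic substitution arises and no sulfone is carried. It is weaker on step economy, since the arene bought in 1 must be made from a long chain, and on mechanism, since several cyclisation modes are open where the chosen key step has one.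

Alternative 2: The cuts are the C4–C3a bond and the C3–CH3 bond. They lead to the macrocyclic benzylic bromide A4 and the (5S)-menthyloxybutenolide A3 of the (1S,2R,5S)-menthyl series. In the forward step a methyl cuprate would add anti to the menthyloxy group and the enolate would be benzylated by A4 anti to the new methyl group, giving the all-trans lactone acetal A5.
- In favour: both carbon stereocentres of the furan ring are set in one flask under auxiliary control, and the union is late and convergent.
- Against: in A5 the oxidation pattern is transposed. The carbon that must become the ring OCH2 is at the acetal level and carries the auxiliary, while the lactone carbonyl must become the methyl ketal, so several redox and deprotection operations follow in the presence of the macrolactone. A4 presupposes the finished macrolide, whose hindered ester still has to be made, and is a solvolytically labile, electron-rich benzylic bromide. The copper-derived enolate is a weaker nucleophile than a lithium lactone enolate.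
- Comparison: step 3 of the chosen plan uses the same anti-alkylation logic but buys the methyl centre, so it sets one centre instead of two and arrives directly at the right oxidation state. Alternative 2 is better in convergence and equal in control of the C3/C3a pair; it is weaker in the number of steps after the key step and leaves the macrolactone problem open.

Alternative 3: Two arene bonds are cut so that C5 and C6 come from the triple bond of the twelve-membered ynoate A7 and the other four arene carbons from the silyl ketene acetal diene A6 built on the furopyran. In the forward step cycloaddition and loss of methanol would give the chelated phenol A8; O-methylation would finish the synthesis.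
- In favour: this is the most convergent plan. The regiochemistry is polarity-matched, the nucleophilic diene terminus meeting the β-carbon of the ynoate. The lactone is closed on an unhindered ynoic acid before the arene exists, and only one step follows the key step.
- Against: A6 combines a ketal, a cyclic enol ether and a silyl ketene acetal and is sensitive to acid and moisture. A7 is an internal, β-alkylated ynoate and a sluggish dienophile, and the ring-fused diene terminus is trisubstituted. The cycloaddition would therefore need heat that A6 may not tolerate, and desilylation or Michael-type pathways compete.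
- Comparison: on step economy after the key step and on convergence this plan is better than the chosen one, and it is equal in avoiding esterification of a hindered benzoic acid. On mechanism it is more demanding, because two fragile partners must meet in a hindered thermal cycloaddition, whereas the chosen plan is a sequence of anion reactions with an intramolecular key step.

Key step: step 11

Remarks on the chemistry:
- Methyl 2,4-dihydroxy-6-methylbenzoate (1) is assumed to be purchasable; it is the oxidation–esterification product of 2,4-dihydroxy-6-methylbenzaldehyde.
- Counted from the lactone oxygen, the sulfonyl group of 19 stands on the fourth ring carbon, O–CH(CH3)–CH2–CH2–CH(SO2Ph), because the carbon that leaves as the carbanion is the former quaternary carbon.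
- 14, 17, 18 and 19 are carried as mixtures of epimers at the sulfonyl-bearing carbon (18 also at the hemiketal carbon).

## Route

Step 1
Reactants: 1 methyl 2,4-dihydroxy-6-methylbenzoate
Product: 3 methyl 4-(benzyloxy)-2-methoxy-6-methylbenzoate, via methyl 4-(benzyloxy)-2-hydroxy-6-methylbenzoate 2 (not isolated)
Conditions: BnBr (1.05 equiv), K2CO3, DMF, rt; then MeI (3 equiv), 50 °C
Reagents that add atoms: benzyl bromide BrCc1ccccc1; iodomethane CI
Why: Williamson etherification in two stages: the 4-OH, para to the ester and not hydrogen-bonded, is the more acidic and more nucleophilic phenol and takes the single equivalent of BnBr; the chelated 2-OH is then methylated by excess MeI on warming.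

Step 2
Reactants: 3 methyl 4-(benzyloxy)-2-methoxy-6-methylbenzoate
Product: 4 methyl 4-(benzyloxy)-3-(chloromethyl)-6-methoxy-2-methylbenzoate
Conditions: ClCH2OCH3 (3 equiv), ZnCl2 (cat.), CH2Cl2, 0 °C to rt
Reagents that add atoms: chloromethyl methyl ether COCCl
Why: Blanc chloromethylation: the free position between OBn and CH3 is ortho to one alkoxy group and para to the other and should react in preference to the ortho/ortho position between the two oxygens, as in the formylation of orcinol dimethyl ether; the ester moderates the ring enough to discourage a second substitution.

Step 3
Reactants: 4 methyl 4-(benzyloxy)-3-(chloromethyl)-6-methoxy-2-methylbenzoate; 5 (S)-4-methyldihydrofuran-2(3H)-one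
Product: 6 methyl 4-(benzyloxy)-6-methoxy-2-methyl-3-{[(3S,4S)-4-methyl-2-oxooxolan-3-yl]methyl}benzoate
Conditions: 5 (1.25 equiv), LiN(i-Pr)2 (1.2 equiv), THF, −78 °C; then 4, DMPU, Bu4NI (cat.), −78 to −20 °C
Reagents that add atoms: none
Why: Alkylation of the lithium enolate of a β-substituted γ-butyrolactone: the benzylic halide approaches the enolate face opposite to the C4 methyl group, so the new C3 centre is set trans (3S,4S), while C4 comes unchanged from 5.

Step 4
Reactants: 6 methyl 4-(benzyloxy)-6-methoxy-2-methyl-3-{[(3S,4S)-4-methyl-2-oxooxolan-3-yl]methyl}benzoate
Product: 7 methyl 4-hydroxy-6-methoxy-2-methyl-3-{[(3S,4S)-4-methyl-2-oxooxolan-3-yl]methyl}benzoate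
Conditions: H2 (1 atm), Pd/C, EtOAc, rt
Reagents that add atoms: none
Why: Hydrogenolysis of the aryl benzyl ether; the lactone, the benzoate and the benzylic C–C bonds are inert, and the stereocentres are not touched.

Step 5
Reactants: 7 methyl 4-hydroxy-6-methoxy-2-methyl-3-{[(3S,4S)-4-methyl-2-oxooxolan-3-yl]methyl}benzoate
Product: 9 methyl (3S,3aS,9aS)-7-methoxy-3,5,9a-trimethyl-2,3,3a,9a-tetrahydro-4H-furo[2,3-b]chromene-6-carboxylate, via hydroxy lactol 8 (not isolated)
Conditions: MeLi (2.2 equiv), THF, −78 °C; aq. NH4Cl; then PPTS (cat.), MgSO4, CH2Cl2, rt
Reagents that add atoms: methyllithium [Li]C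
Why: The first equivalent of MeLi deprotonates the phenol and the second adds to the γ-lactone, stopping at the lithium lactolate at −78 °C; the 2,6-disubstituted benzoate, now para to a phenoxide, should not be attacked. Mild acid ionises lactol 8 to an oxocarbenium ion that the neighbouring phenol traps (ketalisation); the pyran can only close cis on the furan, so C3a fixes the configuration of C9a (S).

Step 6
Reactants: 9 methyl (3S,3aS,9aS)-7-methoxy-3,5,9a-trimethyl-2,3,3a,9a-tetrahydro-4H-furo[2,3-b]chromene-6-carboxylate; 10 1-chloro-4-iodobutane
Product: 11 methyl (3S,3aS,9aS)-5-(5-chloropentyl)-7-methoxy-3,9a-dimethyl-2,3,3a,9a-tetrahydro-4H-furo[2,3-b]chromene-6-carboxylate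
Conditions: LiN(i-Pr)2 (1.2 equiv), THF, −78 °C; then 10 (2 equiv), −78 to −40 °C
Reagents that add atoms: none
Why: Lateral (benzylic) lithiation of the ortho-toluate gives the ester-stabilised dienolate, which is alkylated at the iodide end of 10; the C4 methylene is meta to the ester and not acidified. A dihalide without acidic hydrogens is used because a halide already bearing the sulfone would be deprotonated next to sulfur by this anion and cyclise.

Step 7
Reactants: 11 methyl (3S,3aS,9aS)-5-(5-chloropentyl)-7-methoxy-3,9a-dimethyl-2,3,3a,9a-tetrahydro-4H-furo[2,3-b]chromene-6-carboxylate; 12 sodium benzenesulfinate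
Product: 13 methyl (3S,3aS,9aS)-7-methoxy-3,9a-dimethyl-5-[5-(phenylsulfonyl)pentyl]-2,3,3a,9a-tetrahydro-4H-furo[2,3-b]chromene-6-carboxylate
Conditions: 12 (1.5 equiv), Bu4NI (cat.), DMF, 70 °C
Reagents that add atoms: none
Why: SN2 S-alkylation of the sulfinate, iodide-catalysed, gives the alkyl phenyl sulfone; no other electrophilic site of 11 reacts under these conditions.

Step 8
Reactants: 13 methyl (3S,3aS,9aS)-7-methoxy-3,9a-dimethyl-5-[5-(phenylsulfonyl)pentyl]-2,3,3a,9a-tetrahydro-4H-furo[2,3-b]chromene-6-carboxylate
Product: 14 cyclic keto sulfone: furochromene core of 9 in which C5 and C6 are bridged by –(CH2)4–CH(SO2Ph)–C(=O)– (carbonyl on C6; eight-membered ring; both epimers at the sulfonyl carbon)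
Conditions: LiN(SiMe3)2 (3 equiv), THF, 0 to 45 °C, 0.005 M (slow addition of 13); aq. NH4Cl
Reagents that add atoms: none
Why: Intramolecular acylation of the α-sulfonyl carbanion by the benzoate (Dieckmann/Claisen type): reversible deprotonation and ring closure are pulled forward by irreversible formation of the β-keto sulfone enolate, and the two sp2 atoms of the benzo fusion ease the eight-membered closure. High dilution suppresses the bimolecular Claisen reaction; the new sulfonyl-bearing centre is of no consequence.

Step 9
Reactants: 15 (R)-butane-1,3-diol
Product: 16 (R)-4-iodobutan-2-ol
Conditions: PPh3, I2, imidazole, CH2Cl2, 0 °C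
Reagents that add atoms: iodine II
Why: Garegg–Samuelsson (Appel-type) iodination: the alkoxyphosphonium ion forms and is displaced much faster at the primary than at the secondary hydroxyl, so the stereocentre is untouched.

Step 10
Reactants: 14 cyclic keto sulfone; 16 (R)-4-iodobutan-2-ol
Product: 17 cyclic keto sulfone carrying an (R)-3-hydroxybutyl group on the sulfonyl-bearing α-carbon (quaternary; both epimers)
Conditions: Cs2CO3 (1.5 equiv), 16 (1.5 equiv), DMF, 45 °C
Reagents that add atoms: none
Why: C-Alkylation of the caesium enolate of the β-keto sulfone by a primary iodide creates the quaternary carbon; carbonate is too weak to form the side-chain alkoxide, so the hydroxyl needs no protection and the ring expansion does not start. The (R)-carbinol is carried in from 16.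

Step 11
Reactants: 17 cyclic keto sulfone carrying an (R)-3-hydroxybutyl group on the sulfonyl-bearing α-carbon
Product: 19 lasiodiplactone A carrying PhSO2 on the fourth ring carbon from the lactone oxygen (both epimers), via fused hemiketal 18 (not isolated)
Conditions: KOt-Bu (0.3 equiv), THF, 0 °C to rt; then AcOH
Reagents that add atoms: none
Why: KOt-Bu deprotonates the secondary hydroxyl of 17, the alkoxide adds to the aryl ketone in a 6-exo-trig closure to give the fused hemiketal alkoxide 18, and 18 fragments in a retro-Claisen sense: the bond from the former carbonyl carbon to the quaternary carbon breaks, the hemiketal oxygen becomes the lactone carbonyl, and the charge leaves on the sulfonyl-stabilised carbon. That carbanion is protonated by t-BuOH or by the hydroxyl of another molecule of 17, which carries the chain with catalytic base and makes the fragmentation irreversible. The closest known reaction type is the base-induced ring enlargement of 2-(hydroxyalkyl)-2-sulfonyl- and 2-nitrocycloalkanones to macrolides. The twelve-membered lactone is thus closed not end to end but by merging the eight-membered carbocycle with the six-membered hemiketal ring through cleavage of their common bond, so the only cyclisation event is the six-membered one. No stereocentre of the target is created: the (R)-carbinol keeps its configuration because its C–O bond is never broken, the quaternary centre disappears, and the new CH(SO2Ph) centre forms as both epimers and is erased in step 12. The selectivity needed is cleavage of the carbonyl–C(SO2Ph) bond rather than the carbonyl–aryl bond, secured by the sulfone, which makes its carbon by far the better leaving group. Intermolecular acyl transfer must also be absent, which the non-nucleophilic base and the two ortho substituents shielding the new benzoate secure. Release of medium-ring strain and the gain of ester resonance provide the driving force, and the base-stable ketal is a spectator.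

Step 12
Reactants: 19 lasiodiplactone A carrying PhSO2 on the fourth ring carbon from the lactone oxygen
Product: 20 lasiodiplactone A
Conditions: 6% Na(Hg), Na2HPO4, MeOH–THF, −20 to 0 °C
Reagents that add atoms: none
Why: Reductive desulfonylation with buffered sodium amalgam: electron transfer to the phenyl sulfone cleaves the alkyl C–S bond and the carbon is protonated by MeOH; the hindered, electron-rich benzoate and the ketal should be inert. SmI2–HMPA is avoided because it can cleave benzoate C–O bonds.

## Compound list

1 | methyl 2,4-dihydroxy-6-methylbenzoate | COC(=O)c1c(C)cc(O)cc1O | starting material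
2 | methyl 4-(benzyloxy)-2-hydroxy-6-methylbenzoate | COC(=O)c1c(C)cc(OCc2ccccc2)cc1O | intermediate
3 | methyl 4-(benzyloxy)-2-methoxy-6-methylbenzoate | COC(=O)c1c(C)cc(OCc2ccccc2)cc1OC | intermediate
4 | methyl 4-(benzyloxy)-3-(chloromethyl)-6-methoxy-2-methylbenzoate | COC(=O)c1c(C)c(CCl)c(OCc2ccccc2)cc1OC | intermediate
5 | (S)-4-methyldihydrofuran-2(3H)-one | O=C1C[C@H](C)CO1 | starting material
6 | methyl 4-(benzyloxy)-6-methoxy-2-methyl-3-{[(3S,4S)-4-methyl-2-oxooxolan-3-yl]methyl}benzoate | COC(=O)c1c(C)c(C[C@H]2[C@H](C)COC2=O)c(OCc2ccccc2)cc1OC | intermediate
7 | methyl 4-hydroxy-6-methoxy-2-methyl-3-{[(3S,4S)-4-methyl-2-oxooxolan-3-yl]methyl}benzoate | COC(=O)c1c(C)c(C[C@H]2[C@H](C)COC2=O)c(O)cc1OC | intermediate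
8 | methyl 4-hydroxy-3-{[(3S,4S)-2-hydroxy-2,4-dimethyloxolan-3-yl]methyl}-6-methoxy-2-methylbenzoate (lactol, in equilibrium with the open hydroxy ketone) | COC(=O)c1c(C)c(C[C@H]2[C@H](C)COC2(C)O)c(O)cc1OC | intermediate
9 | methyl (3S,3aS,9aS)-7-methoxy-3,5,9a-trimethyl-2,3,3a,9a-tetrahydro-4H-furo[2,3-b]chromene-6-carboxylate | COc1cc2c(c(C)c1C(=O)OC)C[C@H]1[C@H](C)CO[C@@]1(C)O2 | intermediate
10 | 1-chloro-4-iodobutane | ClCCCCI | starting material
11 | methyl (3S,3aS,9aS)-5-(5-chloropentyl)-7-methoxy-3,9a-dimethyl-2,3,3a,9a-tetrahydro-4H-furo[2,3-b]chromene-6-carboxylate | COc1cc2c(c(CCCCCCl)c1C(=O)OC)C[C@H]1[C@H](C)CO[C@@]1(C)O2 | intermediate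
12 | sodium benzenesulfinate | [Na+].[O-]S(=O)c1ccccc1 | starting material
13 | methyl (3S,3aS,9aS)-7-methoxy-3,9a-dimethyl-5-[5-(phenylsulfonyl)pentyl]-2,3,3a,9a-tetrahydro-4H-furo[2,3-b]chromene-6-carboxylate | COc1cc2c(c(CCCCCS(=O)(=O)c3ccccc3)c1C(=O)OC)C[C@H]1[C@H](C)CO[C@@]1(C)O2 | intermediate
14 | cyclic keto sulfone: furochromene core with C5 and C6 bridged by –(CH2)4–CH(SO2Ph)–C(=O)–, carbonyl on C6, both epimers at the sulfonyl carbon | COc1cc2c(c3c1C(=O)C(S(=O)(=O)c1ccccc1)CCCC3)C[C@H]1[C@H](C)CO[C@@]1(C)O2 | intermediate
15 | (R)-butane-1,3-diol | C[C@@H](O)CCO | starting material
16 | (R)-4-iodobutan-2-ol | C[C@@H](O)CCI | intermediate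
17 | cyclic keto sulfone 14 with an (R)-3-hydroxybutyl group on the sulfonyl-bearing carbon (quaternary, both epimers) | COc1cc2c(c3c1C(=O)C(CC[C@@H](C)O)(S(=O)(=O)c1ccccc1)CCCC3)C[C@H]1[C@H](C)CO[C@@]1(C)O2 | intermediate
18 | fused six-membered hemiketal of 17 (present as its potassium alkoxide) | COc1cc2c(c3c1C1(O)O[C@H](C)CCC1(S(=O)(=O)c1ccccc1)CCCC3)C[C@H]1[C@H](C)CO[C@@]1(C)O2 | intermediate
19 | lasiodiplactone A with PhSO2 on the fourth ring carbon from the lactone oxygen (both epimers) | COc1cc2c(c3c1C(=O)O[C@H](C)CCC(S(=O)(=O)c1ccccc1)CCCC3)C[C@H]1[C@H](C)CO[C@@]1(C)O2 | intermediate
20 | lasiodiplactone A | COc1cc2c(c3c1C(=O)O[C@H](C)CCCCCCC3)C[C@H]1[C@H](C)CO[C@@]1(C)O2 | target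

## Step count and least certain steps

Total: 12 steps. Longest linear sequence: 11 steps (1 to 20 through steps 1–8 and 10–12); step 9 is a one-step side branch.

Step 11 (key step). The fragmentation may stall or run backwards. The hemiketal has to form at a carbonyl flanked by two ortho substituents, the sulfonyl carbanion is a poor leaving group, and unless it is protonated quickly it can re-add across the ring to the new lactone carbonyl.
- Fallback: a seco-acid route that closes the lactone by activating the alcohol instead of the acyl carbon. It sets out from 13 and returns at 19.
- (S)-Butane-1,3-diol is iodinated as in step 9 to (S)-4-iodobutan-2-ol F1 and silylated (t-BuMe2SiCl, imidazole) to tert-butyl{[(2S)-4-iodobutan-2-yl]oxy}dimethylsilane F2.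
- The sulfonyl carbanion of 13 (LiN(i-Pr)2, THF–DMPU, −78 °C, where intermolecular alkylation should outrun the ring closure of step 8) is alkylated with F2 to the silyl ether sulfone ester F3.
- Bu4NF gives the (S)-hydroxy ester F4, and LiOH in DMSO–H2O at 80 °C gives the seco acid F5.
- Mitsunobu macrolactonisation (PPh3, DIAD, toluene, high dilution) inverts the (S)-carbinol and gives 19.

Step 8. Bimolecular Claisen condensation and oligomerisation may outrun the ring closure, because the ester carbonyl is shielded on both sides and eight-membered rings close slowly.
- Fallback: move the ring closure to the aldehyde oxidation level. It sets out from 13 and returns at 14.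
- i-Bu2AlH reduces the ester to the benzylic alcohol F6, and Dess–Martin periodinane gives the aldehyde F7.
- LiN(i-Pr)2 in THF at −78 °C under high dilution adds the sulfonyl carbanion to the unhindered aldehyde to give the cyclic β-hydroxy sulfone F8.
- Dess–Martin oxidation of F8 gives 14.

Step 10. O-Alkylation of the enolate and slow substitution at the congested tertiary carbon may erode the conversion.
- Fallback: conjugate addition followed by enzymatic reduction. It sets out from 14 and returns at 17.
- 14 adds to methyl vinyl ketone (Et3N cat., CH2Cl2) to give the 3-oxobutyl diketone F9.
- The unhindered methyl ketone of F9 is reduced by an alcohol dehydrogenase (chosen by screening to give the (R)-carbinol; NADP+, i-PrOH, phosphate buffer–DMSO, 30 °C) to 17.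

Step 2. The benzylic chloride may alkylate a second arene under the Lewis acid (diarylmethane formation), the benzyl ether may be lost in the acidic medium, and some substitution may leak to the position between the two oxygens.
- Fallback: a formylation route. It sets out from 3 and returns at 4.
- Rieche formylation (Cl2CHOCH3, SnCl4, CH2Cl2, −20 °C) gives methyl 4-(benzyloxy)-3-formyl-6-methoxy-2-methylbenzoate F10.
- NaBH4 gives methyl 4-(benzyloxy)-3-(hydroxymethyl)-6-methoxy-2-methylbenzoate F11, and SOCl2–pyridine converts F11 into 4.

## Further compounds

F1 | step 11 | (S)-4-iodobutan-2-ol | C[C@H](O)CCI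
F2 | step 11 | tert-butyl{[(2S)-4-iodobutan-2-yl]oxy}dimethylsilane | C[C@H](O[Si](C)(C)C(C)(C)C)CCI
F3 | step 11 | sulfone ester 13 alkylated at the α-sulfonyl carbon with the (S)-3-(tert-butyldimethylsilyloxy)butyl group (both epimers at that carbon) | COc1cc2c(c(CCCCC(CC[C@H](C)O[Si](C)(C)C(C)(C)C)S(=O)(=O)c3ccccc3)c1C(=O)OC)C[C@H]1[C@H](C)CO[C@@]1(C)O2
F4 | step 11 | the corresponding (S)-hydroxy methyl ester | COc1cc2c(c(CCCCC(CC[C@H](C)O)S(=O)(=O)c3ccccc3)c1C(=O)OC)C[C@H]1[C@H](C)CO[C@@]1(C)O2
F5 | step 11 | the corresponding (S)-hydroxy acid (seco acid) | COc1cc2c(c(CCCCC(CC[C@H](C)O)S(=O)(=O)c3ccccc3)c1C(=O)O)C[C@H]1[C@H](C)CO[C@@]1(C)O2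
F6 | step 8 | benzylic alcohol from 13 (CO2CH3 reduced to CH2OH) | COc1cc2c(c(CCCCCS(=O)(=O)c3ccccc3)c1CO)C[C@H]1[C@H](C)CO[C@@]1(C)O2
F7 | step 8 | aldehyde from F6 | COc1cc2c(c(CCCCCS(=O)(=O)c3ccccc3)c1C=O)C[C@H]1[C@H](C)CO[C@@]1(C)O2
F8 | step 8 | cyclic β-hydroxy sulfone (secondary alcohol corresponding to 14) | COc1cc2c(c3c1C(O)C(S(=O)(=O)c1ccccc1)CCCC3)C[C@H]1[C@H](C)CO[C@@]1(C)O2
F9 | step 10 | cyclic keto sulfone 14 with a 3-oxobutyl group on the sulfonyl-bearing carbon | COc1cc2c(c3c1C(=O)C(CCC(C)=O)(S(=O)(=O)c1ccccc1)CCCC3)C[C@H]1[C@H](C)CO[C@@]1(C)O2
F10 | step 2 | methyl 4-(benzyloxy)-3-formyl-6-methoxy-2-methylbenzoate | COC(=O)c1c(C)c(C=O)c(OCc2ccccc2)cc1OC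
F11 | step 2 | methyl 4-(benzyloxy)-3-(hydroxymethyl)-6-methoxy-2-methylbenzoate | COC(=O)c1c(C)c(CO)c(OCc2ccccc2)cc1OC
A1 | alternative 1 | sixteen-membered triketo lactone with the (3S,4S)-lactonylmethyl branch | O=C1CC(=O)CC(=O)C(C[C@@H]2C(=O)OC[C@H]2C)C(=O)CCCCCCC[C@@H](C)O1
A2 | alternative 1 | dihydroxy resorcylate macrolactone carrying the butyrolactone side chain | Oc1cc(O)c(C[C@@H]2C(=O)OC[C@H]2C)c2c1C(=O)O[C@H](C)CCCCCCC2
A3 | alternative 2 | (5S)-5-{[(1S,2R,5S)-2-isopropyl-5-methylcyclohexyl]oxy}furan-2(5H)-one | O=C1O[C@H](O[C@H]2C[C@@H](C)CC[C@@H]2C(C)C)C=C1
A4 | alternative 2 | macrocyclic benzylic bromide (methoxymethyl-protected phenol) | COc1cc(OCOC)c(CBr)c2c1C(=O)O[C@H](C)CCCCCCC2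
A5 | alternative 2 | all-trans 3-(arylmethyl)-4-methyl-5-menthyloxy butyrolactone on the macrocycle | COc1cc(OCOC)c(C[C@@H]3C(=O)O[C@H](O[C@H]4C[C@@H](C)CC[C@@H]4C(C)C)[C@H]3C)c2c1C(=O)O[C@H](C)CCCCCCC2
A6 | alternative 3 | silyl ketene acetal diene on the (3S,3aS,7aS)-furopyran | COC(O[Si](C)(C)C)=CC1=CC[C@H]2[C@H](C)CO[C@@]2(C)O1
A7 | alternative 3 | (R)-12-methyloxacyclododec-3-yn-2-one | C[C@@H]1CCCCCCCC#CC(=O)O1
A8 | alternative 3 | O-desmethyl lasiodiplactone A | Oc1cc2c(c3c1C(=O)O[C@H](C)CCCCCCC3)C[C@H]1[C@H](C)CO[C@@]1(C)O2
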